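**Retrosynthetic overview**
1. Feature: ring A'' (C4a''–C8a'') is a 1,3,5-trioxygenated benzene. Its C8'', the carbon bonded to C8 of ring A, lies between the oxygen-bearing C7'' and C8a'' and para to the oxygen-bearing C5''.
2. Key disconnection: cutting C8a''–C8'', C6''–C7'' and C4a''–C8a'' takes ring A'' back to 3-ethoxycyclobutenone (C8a'', C6'', C5'', C4a'') and an aryl triisopropylsiloxyalkyne (C8'', C7''). The alkyne already holds the C8–C8'' bond as an aryl–alkyne bond.
3. Endgame: both pyranone rings C (bonds C4–C4a and O1–C2, and their primed counterparts) come from a biphenyl-2,2',6,6'-tetraol and two molecules of ethyl 4-methoxybenzoylacetate, which carry rings B. The 4-O-alkyl groups block closure to 6-linked isomers and are cleaved last from the peri 5/5'' positions.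
4. The siloxyalkyne derives from 2,4,6-trihydroxybenzaldehyde (ring A) by etherification, one-carbon homologation to the arylalkyne, and oxygenation/silylation of its acetylide.
5. Order of rings: A (bought), A'' (benzannulation), then both rings C at once; rings B arrive preformed.

Key step: step 5

Assumption: the target SMILES carries no descriptor for the C8–C8'' axis and the molecule has no stereocentre, so the racemic atropisomer mixture is the goal; 3-ethoxycyclobut-2-en-1-one is taken as a catalogue reagent.

**Route**

Step 1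
Reactants: 1 2,4,6-trihydroxybenzaldehyde
Product: 2 2,6-dihydroxy-4-methoxybenzaldehyde
Conditions: Me2SO4 (1.0 equiv), K2CO3 (1.0 equiv), acetone, rt
Reagents that add atoms: dimethyl sulfate, COS(=O)(=O)OC
Why: Williamson O-methylation with one equivalent of reagent, in which the 4-OH is the most acidic hydroxyl and is neither hydrogen-bonded to nor crowded by the formyl group, the hard electrophile favours O- over C-methylation, the behaviour parallels the familiar 4-O-monomethylation of phloroacetophenone, and over-methylated material is removed by chromatography.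

Step 2
Reactants: 2 2,6-dihydroxy-4-methoxybenzaldehyde
Product: 3 2,6-bis(benzyloxy)-4-methoxybenzaldehyde
Conditions: BnBr (2.5 equiv), K2CO3 (3 equiv), DMF, 60 °C
Reagents that add atoms: benzyl bromide, BrCc1ccccc1
Why: Williamson etherification, in which warm DMF with excess carbonate overcomes the intramolecular hydrogen bonds so that both ortho hydroxyls are benzylated while the aldehyde stays inert.

Step 3
Reactants: 3 2,6-bis(benzyloxy)-4-methoxybenzaldehyde
Product: 4 1,3-bis(benzyloxy)-2-ethynyl-5-methoxybenzene
Conditions: dimethyl (1-diazo-2-oxopropyl)phosphonate (1.5 equiv), K2CO3, MeOH/THF, rt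
Reagents that add atoms: dimethyl (1-diazo-2-oxopropyl)phosphonate, CC(=O)C(=[N+]=[N-])P(=O)(OC)OC
Why: Seyferth–Gilbert homologation in the Ohira–Bestmann variant, in which the diazomethylphosphonate anion released by methanolysis olefinates the non-enolisable aldehyde and loss of N2 with a 1,2-hydride shift gives the terminal alkyne under conditions that leave aryl ethers untouched.

Step 4
Reactants: 4 1,3-bis(benzyloxy)-2-ethynyl-5-methoxybenzene
Product: 7 {[2,6-bis(benzyloxy)-4-methoxyphenyl]ethynyloxy}triisopropylsilane, via lithium acetylide 5 (not isolated), via lithium ynolate 6 (not isolated)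
Conditions: n-BuLi (1.0 equiv), THF, −78 °C; cannulated into t-BuOOLi (from anhydrous t-BuOOH and LiHMDS, THF, −78 °C), then 0 °C; TIPSOTf, −78 to 0 °C; rapid filtration through Et3N-deactivated silica
Reagents that add atoms: tert-butyl hydroperoxide, CC(C)(C)OO; triisopropylsilyl trifluoromethanesulfonate, CC(C)[Si](OS(=O)(=O)C(F)(F)F)(C(C)C)C(C)C
Why: Electrophilic oxygenation of a lithium acetylide by lithium tert-butyl peroxide gives the ynolate, the bulky oxophilic silyl triflate traps it on oxygen rather than carbon, and the alkyne C–H is removed far faster than any benzylic C–H so the benzyl ethers survive.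

Step 5
Reactants: 7 {[2,6-bis(benzyloxy)-4-methoxyphenyl]ethynyloxy}triisopropylsilane; 8 3-ethoxycyclobut-2-en-1-one
Product: 13 2',6'-bis(benzyloxy)-4-ethoxy-4'-methoxy-6-(triisopropylsilyloxy)biphenyl-2-ol, via 3-ethoxyvinylketene 9 (not isolated), via 4-vinylcyclobutenone adduct 10 (not isolated), via dienylketene 11 (not isolated), via cyclohexadienone 12 (not isolated)
Conditions: 8 (2 equiv, in two portions), toluene, sealed tube, 110 °C then 150 °C
Reagents that add atoms: none
Why: Danheiser benzannulation: heat opens 8 by four-electron electrocyclic cleavage of its C1–C4 bond to vinylketene 9, and the nucleophilic, aryl-bearing alkyne carbon of 7 attacks the ketene carbon in a [2+2] cycloaddition that gives cyclobutenone 10 and sets C8a''–C8'' and C6''–C7''. At the higher temperature 10 opens reversibly to dienylketene 11, and the isomer with the ethoxyvinyl group turned inward is drained by a six-electron electrocyclisation that joins the ketene carbon to the terminal CH2 (C4a''–C8a''); this is the mode by which the six-membered ring A'' closes, and dienone 12 then tautomerises to phenol 13. The closest known reaction is the benzannulation of cyclobutenones with triisopropylsiloxyalkynes to resorcinol monosilyl ethers, and what is untested here is only the alkyne substituent, an aryl group with two ortho benzyloxy groups. The selectivity needed is the orientation of the [2+2] step, and it is secured by the polarisation of the ynol silyl ether, whose oxygen pushes electron density onto the carbon that bears ring A, so the aryl group ends between the free OH (future O1'') and OTIPS (future 7''-O) with OEt para to it (C5''). The C8–C8'' bond is present before ring A'' exists, so no hindered aryl–aryl coupling is required, and no stereocentre or stereogenic axis arises because ring A of 13 is symmetric about the axis.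

Step 6
Reactants: 13 2',6'-bis(benzyloxy)-4-ethoxy-4'-methoxy-6-(triisopropylsilyloxy)biphenyl-2-ol
Product: 14 2',6'-bis(benzyloxy)-4-ethoxy-4'-methoxybiphenyl-2,6-diol
Conditions: TBAF/AcOH (1:1, 1.2 equiv), THF, 0 °C
Reagents that add atoms: none
Why: Fluoride-induced cleavage of an aryl silyl ether driven by the strong Si–F bond, with acetic acid buffering to keep the electron-rich resorcinol protonated and less prone to air oxidation, while benzyl and alkyl ethers are inert.

Step 7
Reactants: 14 2',6'-bis(benzyloxy)-4-ethoxy-4'-methoxybiphenyl-2,6-diol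
Product: 15 4-ethoxy-4'-methoxybiphenyl-2,2',6,6'-tetraol
Conditions: H2 (1 atm), 10% Pd/C, EtOAc/EtOH, rt; handled under argon
Reagents that add atoms: none
Why: Catalytic hydrogenolysis of benzyl aryl ethers, which leaves methyl and ethyl ethers and the arene rings untouched at atmospheric pressure and room temperature.

Step 8
Reactants: 15 4-ethoxy-4'-methoxybiphenyl-2,2',6,6'-tetraol; 16 ethyl 4-methoxybenzoylacetate
Product: 18 5''-ethoxy-7,7''-dihydroxy-5,4',4'''-trimethoxy-8,8''-biflavone, via bis(1,3-diketone) 17 (not isolated)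
Conditions: 16 (3 equiv), neat, N2, microwave, 240 °C, EtOH and H2O vented
Reagents that add atoms: none
Why: Mentzer thermal pyrone synthesis, in which the β-keto ester loses EtOH to an aroylketene that C-acylates each phloroglucinol-type ring at one of its two equivalent free CH positions, the acyl group then lies between one free OH and the blocked 4-O-alkyl group so cyclodehydration can only use the OH next to the biaryl bond and gives the 8,8''-linked flavone, and the first pyranone deactivates its own ring so the second equivalent goes to the other ring.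

Step 9
Reactants: 18 5''-ethoxy-7,7''-dihydroxy-5,4',4'''-trimethoxy-8,8''-biflavone
Product: 19 target
Conditions: BCl3 (1 M in CH2Cl2, 8 equiv), CH2Cl2, −20 °C to rt; then 1 M HCl/MeOH
Reagents that add atoms: none
Why: Chelation-directed ether cleavage, in which BCl3 bridges each C4 carbonyl oxygen and the peri 5-OMe or 5''-OEt oxygen and chloride removes the alkyl group, whereas the unchelated 4'- and 4'''-methoxy groups are inert to BCl3 at or below room temperature and the mild conditions avoid Wessely–Moser isomerisation of the 8,8'' linkage.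

**Compound list**
1 | 2,4,6-trihydroxybenzaldehyde | O=Cc1c(O)cc(O)cc1O | starting material
2 | 2,6-dihydroxy-4-methoxybenzaldehyde | COc1cc(O)c(C=O)c(O)c1 | intermediate
3 | 2,6-bis(benzyloxy)-4-methoxybenzaldehyde | COc1cc(OCc2ccccc2)c(C=O)c(OCc2ccccc2)c1 | intermediate
4 | 1,3-bis(benzyloxy)-2-ethynyl-5-methoxybenzene | C#Cc1c(OCc2ccccc2)cc(OC)cc1OCc1ccccc1 | intermediate
5 | lithium [2,6-bis(benzyloxy)-4-methoxyphenyl]acetylide | [Li]C#Cc1c(OCc2ccccc2)cc(OC)cc1OCc1ccccc1 | intermediate
6 | lithium [2,6-bis(benzyloxy)-4-methoxyphenyl]ethynolate | [Li+].[O-]C#Cc1c(OCc2ccccc2)cc(OC)cc1OCc1ccccc1 | intermediate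
7 | {[2,6-bis(benzyloxy)-4-methoxyphenyl]ethynyloxy}triisopropylsilane | COc1cc(OCc2ccccc2)c(C#CO[Si](C(C)C)(C(C)C)C(C)C)c(OCc2ccccc2)c1 | intermediate
8 | 3-ethoxycyclobut-2-en-1-one | CCOC1=CC(=O)C1 | starting material
9 | 3-ethoxybuta-1,3-dien-1-one (3-ethoxyvinylketene) | CCOC(=C)C=C=O | intermediate
10 | 2-[2,6-bis(benzyloxy)-4-methoxyphenyl]-4-(1-ethoxyvinyl)-3-(triisopropylsilyloxy)cyclobut-2-en-1-one (racemic at C4, transient) | CCOC(=C)C1C(=O)C(c2c(OCc3ccccc3)cc(OC)cc2OCc2ccccc2)=C1O[Si](C(C)C)(C(C)C)C(C)C | intermediate
11 | (3E)-2-[2,6-bis(benzyloxy)-4-methoxyphenyl]-5-ethoxy-3-(triisopropylsilyloxy)hexa-1,3,5-trien-1-one (ketene carbon chain and ethoxyvinyl group cis on C3=C4) | CCOC(=C)/C=C(\C(=C=O)c1c(OCc2ccccc2)cc(OC)cc1OCc1ccccc1)O[Si](C(C)C)(C(C)C)C(C)C | intermediate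
12 | 2-[2,6-bis(benzyloxy)-4-methoxyphenyl]-5-ethoxy-3-(triisopropylsilyloxy)cyclohexa-2,4-dien-1-one | CCOC1=CC(O[Si](C(C)C)(C(C)C)C(C)C)=C(c2c(OCc3ccccc3)cc(OC)cc2OCc2ccccc2)C(=O)C1 | intermediate
13 | 2',6'-bis(benzyloxy)-4-ethoxy-4'-methoxy-6-(triisopropylsilyloxy)biphenyl-2-ol | CCOc1cc(O)c(-c2c(OCc3ccccc3)cc(OC)cc2OCc2ccccc2)c(O[Si](C(C)C)(C(C)C)C(C)C)c1 | intermediate
14 | 2',6'-bis(benzyloxy)-4-ethoxy-4'-methoxybiphenyl-2,6-diol | CCOc1cc(O)c(-c2c(OCc3ccccc3)cc(OC)cc2OCc2ccccc2)c(O)c1 | intermediate
15 | 4-ethoxy-4'-methoxybiphenyl-2,2',6,6'-tetraol | CCOc1cc(O)c(-c2c(O)cc(OC)cc2O)c(O)c1 | intermediate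
16 | ethyl 4-methoxybenzoylacetate | CCOC(=O)CC(=O)c1ccc(OC)cc1 | starting material
17 | 4-ethoxy-4'-methoxy-3,3'-bis[3-(4-methoxyphenyl)-3-oxopropanoyl]biphenyl-2,2',6,6'-tetraol | CCOc1cc(O)c(-c2c(O)cc(OC)c(C(=O)CC(=O)c3ccc(OC)cc3)c2O)c(O)c1C(=O)CC(=O)c1ccc(OC)cc1 | intermediate
18 | 5''-ethoxy-7,7''-dihydroxy-5,4',4'''-trimethoxy-8,8''-biflavone (racemic axis) | COc1ccc(-c2cc(=O)c3c(OC)cc(O)c(-c4c(O)cc(OCC)c5c(=O)cc(-c6ccc(OC)cc6)oc45)c3o2)cc1 | intermediate
19 | target (racemic axis) | COc1ccc(-c2cc(=O)c3c(O)cc(O)c(-c4c(O)cc(O)c5c(=O)cc(-c6ccc(OC)cc6)oc45)c3o2)cc1 | target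

**Totals**
- Total step count: 9.
- Longest linear sequence: 9 steps (1 to 19); 8 and 16 enter as bought partners.

**Steps most likely to fail**

**Step 5.**
- What may go wrong:
  - The vinylogous-ester cyclobutenone may open too slowly.
  - The vinylketene may be lost to self-condensation or to acylation of phenol already formed.
  - The [2+2] addition may be retarded by the two benzyloxy groups flanking the attacking alkyne carbon.
  - The cascade may stall before the second ring opening.
- Fallback: aryl–aryl coupling in place of ring construction, setting out from aldehyde 3. Pinnick oxidation (NaClO2, NaH2PO4, 2-methyl-2-butene, t-BuOH/H2O) should give 2,6-bis(benzyloxy)-4-methoxybenzoic acid F1. Decarboxylative iodination of this electron-rich acid (I2, K3PO4, MeCN, 100 °C) should give 1,3-bis(benzyloxy)-2-iodo-5-methoxybenzene F2. Ullmann homocoupling (activated Cu bronze, DMF, 150 °C) should give 2,2',6,6'-tetrakis(benzyloxy)-4,4'-dimethoxybiphenyl F3. Hydrogenolysis under the conditions of step 7 should give 4,4'-dimethoxybiphenyl-2,2',6,6'-tetraol F4. Annulation with 16 under the conditions of step 8 should give 7,7''-dihydroxy-5,5'',4',4'''-tetramethoxy-8,8''-biflavone F5. BCl3 under the conditions of step 9 then removes both 5-O-methyl groups, and the fallback comes back to the route at 19.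

**Step 8.**
- What may go wrong:
  - The second annulation may remain incomplete.
  - O-acylation may occur without acyl migration to carbon.
  - Pechmann-type closure may compete.
  - At this temperature, dehydrative ether formation between the 2- and 2'-hydroxyls may consume the tetraol.
- Fallback: stepwise construction of the pyranones at low temperature, setting out from tetraol 15. A Houben–Hoesch reaction (MeCN, ZnCl2, HCl gas, Et2O, 0 °C) should precipitate the 3,3'-bis(ketiminium chloride) F6, which limits acylation to one group per ring. Hydrolysis in boiling water should give 3,3'-diacetyl-4-ethoxy-4'-methoxybiphenyl-2,2',6,6'-tetraol F7. Excess LiHMDS (THF, −78 to −10 °C) forms the tetraphenoxide bis-enolate. 4-Methoxybenzoyl chloride (2 equiv) should then C-aroylate both enolates, a Baker–Venkataraman-type diketone synthesis without the O-acyl detour, to give 17, now isolated. Catalytic H2SO4 in AcOH at 95 °C closes both rings, and the fallback comes back to the route at 18.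

**Step 4.**
- What may go wrong:
  - Oxygen transfer to the acetylide may be incomplete.
  - The ynolate may be silylated on carbon.
  - The electron-rich siloxyalkyne may be protonated and hydrolysed during isolation.
- Fallback: the ynolate is made by carbenoid rearrangement instead of acetylide oxidation, setting out from aldehyde 3. Addition of LiCHBr2 (CH2Br2, LDA, THF, −78 °C) should give 1-[2,6-bis(benzyloxy)-4-methoxyphenyl]-2,2-dibromoethanol F8. Dess–Martin periodinane (CH2Cl2, rt) should give 1-[2,6-bis(benzyloxy)-4-methoxyphenyl]-2,2-dibromoethanone F9. LiHMDS followed by n-BuLi (THF, −78 °C, then warming) effects enolisation, bromine–lithium exchange and the 1,2-aryl shift that underlies the Kowalski homologation. This delivers ynolate 6, which is silylated with TIPSOTf, and the fallback comes back to the route at 7. The crude product can be carried directly into step 5.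

**Further compounds**
F1 | step 5 | 2,6-bis(benzyloxy)-4-methoxybenzoic acid | COc1cc(OCc2ccccc2)c(C(=O)O)c(OCc2ccccc2)c1
F2 | step 5 | 1,3-bis(benzyloxy)-2-iodo-5-methoxybenzene | COc1cc(OCc2ccccc2)c(I)c(OCc2ccccc2)c1
F3 | step 5 | 2,2',6,6'-tetrakis(benzyloxy)-4,4'-dimethoxybiphenyl | COc1cc(OCc2ccccc2)c(-c2c(OCc3ccccc3)cc(OC)cc2OCc2ccccc2)c(OCc2ccccc2)c1
F4 | step 5 | 4,4'-dimethoxybiphenyl-2,2',6,6'-tetraol | COc1cc(O)c(-c2c(O)cc(OC)cc2O)c(O)c1
F5 | step 5 | 7,7''-dihydroxy-5,5'',4',4'''-tetramethoxy-8,8''-biflavone | COc1ccc(-c2cc(=O)c3c(OC)cc(O)c(-c4c(O)cc(OC)c5c(=O)cc(-c6ccc(OC)cc6)oc45)c3o2)cc1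
F6 | step 8 | 3,3'-bis(1-iminioethyl)-4-ethoxy-4'-methoxybiphenyl-2,2',6,6'-tetraol dichloride | CCOc1cc(O)c(-c2c(O)cc(OC)c(C(C)=[NH2+])c2O)c(O)c1C(C)=[NH2+].[Cl-].[Cl-]
F7 | step 8 | 3,3'-diacetyl-4-ethoxy-4'-methoxybiphenyl-2,2',6,6'-tetraol | CCOc1cc(O)c(-c2c(O)cc(OC)c(C(C)=O)c2O)c(O)c1C(C)=O
F8 | step 4 | 1-[2,6-bis(benzyloxy)-4-methoxyphenyl]-2,2-dibromoethanol (racemic) | COc1cc(OCc2ccccc2)c(C(O)C(Br)Br)c(OCc2ccccc2)c1
F9 | step 4 | 1-[2,6-bis(benzyloxy)-4-methoxyphenyl]-2,2-dibromoethanone | COc1cc(OCc2ccccc2)c(C(=O)C(Br)Br)c(OCc2ccccc2)c1
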